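## The problem

The target 17 is a flavone in which benzene ring A is fused to 4-pyranone ring C and catechol ring B sits on C2; it has no stereocentre, so the synthesis has to solve regiochemistry and functional-group tolerance only. Ring A carries oxygen on four of its six carbons (C5, C6, C7 and C8a), and its only hydrogen is on C8. Of the five phenolic oxygens only O6 bears the sulfate, although the 7- and 4'-hydroxyls are the more acidic and more reactive, so O6 must be the only free hydroxyl at the moment of sulfation. The aryl hydrogen sulfate will not survive Brønsted or Lewis acids or hot protic media. The free trihydroxylated ring A and the catechol oxidise easily, and the C2–C3 double bond is a Michael acceptor that can also be hydrogenated. The feature that makes the key step possible is that C6 and C8a are para, so that O6 and O1 are the two oxygens of a hydroquinone. Ring A is therefore a masked 2,6-dioxygenated 1,4-benzoquinone whose two equivalent C–H carbons become C4a and C8: acylation at one of them leaves one hydroxyl next to the ketone (future O1) and a remote one that is the 6-OH.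

## Retrosynthesis

**17 to 15, via 16.** The last cut goes through the two C–O bonds of the diphenylmethylene ketal on ring B. With the sulfate in place the final deprotection should be neutral, so hydrogenolysis is preferred over acid hydrolysis of the ketal. The sodium salt 16 is protonated to the acid form 17 only at the very end. The forward step has to spare the C2–C3 double bond and the S–O bond.

**15 to 13, via 14.** Next the two O–CH3 bonds at O5 and O7 are cut. Methyl is dictated by the photochemical step, in which any ether with a weak C–H bond next to oxygen would be attacked. The cleavage must then be nucleophilic and basic, because Lewis-acidic boron halides would remove both the sulfate and the ketal. An aryl sulfate monoanion tolerates base, so a thiolate is chosen. Both methoxy groups are activated by the pyranone carbonyl (O7 para-vinylogous, O5 peri). The trisodium salt 14 is the species present in the flask.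

**13 to 11, via 12.** The O6–S bond is cut. In 11 every other oxygen is capped (two methyl ethers, the ketal, the ring oxygen), so sulfation cannot go astray. This is the point of the whole design and the reason why sulfation precedes demethylation.

**11 to 9, via 10.** The O1–C2 bond of ring C is cut, which gives the o-hydroxyaryl ynone 9. Compared with the neighbouring 1,3-diketone disconnection, the ynone needs no acid for dehydration, which the ketal would not like. An amine-mediated closure through enaminone 10 is 6-endo by construction and excludes the aurone. The second hydroxyl of 9 is meta to the ketone and cannot cyclise.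

**9 to 7 + 8.** The C4–C4a bond is cut. This reveals the commercial 2,6-dimethoxy-1,4-benzoquinone 8 and the ring B ynal 7. Photochemical acylation of the quinone by the aldehyde makes the bond and delivers the hydroquinone oxidation level in the same step, so no protecting group is ever placed on O6 or O1. A Friedel–Crafts or Fries approach to the same ketone would need a differentiated tetraoxygenated benzene and acid. The forward reaction must abstract the formyl hydrogen faster than the excited quinone adds to the alkyne.

**7 to 1 + 2, via 3, 4, 5 and 6.** The formyl carbon is cut from the alkyne (formylation of acetylide 5 through adduct 6). The alkyne carbon is cut from the aryl aldehyde 3 (one-carbon homologation to 4). The ketal is cut to 3,4-dihydroxybenzaldehyde 1 and dichlorodiphenylmethane 2. The ketal is chosen because its central carbon has no hydrogen and because it is stable to base, organolithiums and thiolate.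

## Roads not taken

Alternative 1: The cut is the O1–C8a bond. The precursor would be 1-[2,4-bis(benzyloxy)-3-hydroxyphenyl]-3-[3,4-bis(benzyloxy)phenyl]propane-1,3-dione A1. Anodic oxidation would give a phenoxonium ion, the enol oxygen would attack the carbon para to the phenol oxygen, and loss of a proton would give 5,7-bis(benzyloxy)-2-[3,4-bis(benzyloxy)phenyl]-6-hydroxychromen-4-one A2.

- Merits: A2 has benzyl ethers only and a lone 6-OH, so sulfation and one hydrogenolysis would finish the synthesis. That endgame is shorter and gentler than the one chosen here, which must cleave two methyl ethers next to a sulfate.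
- Weak points: the carbon to be attacked is ortho to the acyl group and is the least electron-rich position of a deactivated phenol. The veratrole-like ring B and the benzyl ethers should oxidise at similar potentials. A2, a para-alkoxyphenol, is easier to oxidise than A1 and may go on to a quinone. A1 also needs a trioxygenated acetophenone benzylated at the chelated 2-hydroxyl but not at the 3-hydroxyl, against the natural order of reactivity.
- Comparison: the chosen plan gives up the better endgame of this road and gains a ring A bond formation of a known reaction type.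

Alternative 2: The cut is the O1–C2 bond, opened and formed again. In hot hydriodic acid the 8-oxygenated isomer 5,8-dihydroxy-7,3',4'-trimethoxyflavone A3 would be demethylated, opened to the 1,3-diketone and closed again through the former 5-oxygen, which gives 6-hydroxyluteolin A4.

- Merits: the chemistry is classical, needs no photochemistry, and should reach the carbon–oxygen skeleton in fewer steps than the chosen plan.
- Weak points: A4 has five free hydroxyls and no handle that singles out O6, and the 7- and 4'-hydroxyls would be sulfated first. The conditions exclude any protecting group on A3 that could carry a differentiation through the step, and the isomerisation may stop at a mixture of A3-derived and A4-type flavones.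
- Comparison: this road is better for the aglycone but leaves the central problem unsolved. The chosen plan uses more steps and in return delivers O6 as the only free hydroxyl.

Alternative 3: The cut is the C6–O bond, with the O–S bond already in the reagent. The phenolate of 4,6-bis(benzyloxy)-2-hydroxyacetophenone A5 would attack a peroxide oxygen of K2S2O8 through its para carbon and give potassium 3-acetyl-2,6-bis(benzyloxy)-4-hydroxyphenyl sulfate A6 directly.

- Merits: the sulfate position is settled by mechanism, the reagents are cheap, only benzyl ethers are present, and the step count could be lower than in the chosen plan. In these respects this road is better.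
- Weak points: Elbs oxidations usually stop at low conversion, and the para carbon of A5 lies between two benzyloxy groups. The sulfate of A6 must then survive the whole flavone assembly, where acidic cyclodehydration or hot oxidative chalcone closure threatens it. Every intermediate after A6 is a salt that is awkward to purify.
- Comparison: the chosen plan keeps the sulfate out of all C–C and ring-forming chemistry and exposes it to only two later steps. The price is the thiolate demethylation.

Key step: step 4

Assumption: the target is drawn as the free hydrogen sulfate; because aryl hydrogen sulfates hydrolyse in their acid form, the sulfate is carried as its sodium salt and protonated with one equivalent of acid only at the end of the last step.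

## Route

Step 1
Reactants: 1 3,4-dihydroxybenzaldehyde; 2 dichlorodiphenylmethane
Product: 3 2,2-diphenyl-1,3-benzodioxole-5-carbaldehyde
Conditions: Ph2CCl2 (1.5 equiv), Ph2O, 175 °C, 30 min
Reagents that add atoms: none
Why: Thermal ketalisation of a catechol with a gem-dichloride (double O-alkylation through the stabilised diarylchloromethyl cation); the aldehyde is inert and HCl leaves as gas.

Step 2
Reactants: 3 2,2-diphenyl-1,3-benzodioxole-5-carbaldehyde
Product: 4 5-ethynyl-2,2-diphenyl-1,3-benzodioxole
Conditions: dimethyl (1-diazo-2-oxopropyl)phosphonate, K2CO3, MeOH/THF, 0 °C to rt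
Reagents that add atoms: dimethyl (1-diazo-2-oxopropyl)phosphonate, CC(=O)C(=[N+]=[N-])P(=O)(OC)OC
Why: Seyferth–Gilbert homologation in the Ohira–Bestmann variant: methanolysis frees the diazophosphonate anion, which olefinates the aldehyde and loses N2 with 1,2-hydrogen shift to the terminal alkyne; the ketal is stable to K2CO3 in MeOH.

Step 3
Reactants: 4 5-ethynyl-2,2-diphenyl-1,3-benzodioxole
Product: 7 3-(2,2-diphenyl-1,3-benzodioxol-5-yl)prop-2-ynal, via lithium acetylide 5 (not isolated), via lithium aminoalkoxide 6 (not isolated)
Conditions: n-BuLi, THF, −78 °C; DMF, −78 to 0 °C; inverse quench into aq KH2PO4/MTBE, 5 °C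
Reagents that add atoms: N,N-dimethylformamide, CN(C)C=O
Why: Formylation of a lithium acetylide with DMF; acetylide 5 adds to DMF to give the stable tetrahedral adduct 6, which releases ynal 7 only on inverse quench into buffer, so that the liberated dimethylamine is protonated before it can add to the ynal.

Step 4
Reactants: 7 3-(2,2-diphenyl-1,3-benzodioxol-5-yl)prop-2-ynal; 8 2,6-dimethoxy-1,4-benzoquinone
Product: 9 1-(3,6-dihydroxy-2,4-dimethoxyphenyl)-3-(2,2-diphenyl-1,3-benzodioxol-5-yl)prop-2-yn-1-one
Conditions: 8 (1.0 equiv), 7 (1.5 equiv), PhCF3 (0.05 M), Ar, 450 nm LEDs, 20 °C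
Reagents that add atoms: none
Why: Blue light should excite only quinone 8 (ynal 7 and the ketal do not absorb at 450 nm), and its n,π* triplet abstracts the weakly bound formyl hydrogen of 7 to give a semiquinone and an alkynoyl radical. This σ-acyl radical cannot lose CO without forming an alkynyl radical, so it survives to bond to an unsubstituted quinone carbon (by direct radical combination, by addition to ground-state 8 in a chain, or by coupling at oxygen followed by acyl shift), and enolisation gives acylhydroquinone 9. The closest known reaction is the photo-Friedel–Crafts acylation of 1,4-quinones with aldehydes, established for alkyl, aryl and α,β-unsaturated aldehydes and applied here to a conjugated ynal and a dialkoxyquinone. Only the C4–C4a bond is formed; no ring closes and no stereocentre arises. Site selectivity needs no control because the two C–H carbons of 8 are equivalent by symmetry, and the product, being a hydroquinone, is not acylated again. Chemoselectivity requires that hydrogen abstraction from the CHO group outruns addition of the triplet quinone to the alkyne and abstraction elsewhere; this is secured by the formyl C–H being the weakest bond present, by methyl ethers on ring A, by a ketal carbon without hydrogen on ring B, by the electron-poor alkyne, and by a non-polar solvent without abstractable hydrogen that disfavours electron transfer from ring B. Product 9 is an o-hydroxyaryl ketone that can dissipate excitation by intramolecular proton transfer and should persist under the lamp.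

Step 5
Reactants: 9 1-(3,6-dihydroxy-2,4-dimethoxyphenyl)-3-(2,2-diphenyl-1,3-benzodioxol-5-yl)prop-2-yn-1-one
Product: 11 2-(2,2-diphenyl-1,3-benzodioxol-5-yl)-6-hydroxy-5,7-dimethoxy-4H-chromen-4-one, via diethylamino enone 10 (not isolated)
Conditions: Et2NH (5 equiv), degassed EtOH/THF, Ar, rt then 60 °C
Reagents that add atoms: none
Why: Amine-mediated flavone closure: conjugate addition of Et2NH gives enaminone 10, the ortho hydroxyl adds to the β-carbon (6-endo oxa-Michael) and the amine is eliminated, so the 5-exo aurone pathway is not available; the meta hydroxyl cannot reach the enone and stays free as the 6-OH.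

Step 6
Reactants: 11 2-(2,2-diphenyl-1,3-benzodioxol-5-yl)-6-hydroxy-5,7-dimethoxy-4H-chromen-4-one
Product: 13 sodium 2-(2,2-diphenyl-1,3-benzodioxol-5-yl)-5,7-dimethoxy-4-oxo-4H-chromen-6-yl sulfate, via pyridinium sulfate salt 12 (not isolated)
Conditions: SO3·pyridine (4 equiv), pyridine, 60 °C; aq NaHCO3
Reagents that add atoms: sulfur trioxide–pyridine complex, O=S(=O)([O-])[n+]1ccccc1; sodium hydrogencarbonate, OC(=O)[O-].[Na+]
Why: O-Sulfonation of a phenol with an SO3–amine complex; the 6-OH is the only hydroxyl in 11, so no regiochemical question arises, 2,6-dialkoxyphenols are sulfated under these conditions, and the ketal tolerates the non-acidic medium; NaHCO3 exchanges pyridinium for sodium.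

Step 7
Reactants: 13 sodium 2-(2,2-diphenyl-1,3-benzodioxol-5-yl)-5,7-dimethoxy-4-oxo-4H-chromen-6-yl sulfate
Product: 15 sodium 2-(2,2-diphenyl-1,3-benzodioxol-5-yl)-5,7-dihydroxy-4-oxo-4H-chromen-6-yl sulfate, via trisodium diphenoxide 14 (not isolated)
Conditions: NaSEt (8 equiv), DMF, Ar, 120 °C; cool, AcOH to pH 5
Reagents that add atoms: none
Why: SN2 O-demethylation of aryl methyl ethers by thiolate; both leaving phenoxides are stabilised by the pyranone carbonyl (O7 para-vinylogous, O5 peri), the sulfate monoanion is a poor electrophile at sulfur and is stable to base, and the ketal has no carbon open to thiolate attack; mild acidification protonates the phenoxides of 14 without touching the sulfate.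

Step 8
Reactants: 15 sodium 2-(2,2-diphenyl-1,3-benzodioxol-5-yl)-5,7-dihydroxy-4-oxo-4H-chromen-6-yl sulfate
Product: 17 2-(3,4-dihydroxyphenyl)-5,7-dihydroxy-4-oxo-4H-chromen-6-yl hydrogen sulfate, via sodium salt 16 (not isolated)
Conditions: H2 (1 atm), 10% Pd/C, MeOH/THF, rt; filter; HCl (1.0 equiv), H2O, 0 °C; C18 desalting, freeze-drying
Reagents that add atoms: none
Why: Hydrogenolysis of the two doubly benzylic C–O bonds of the diphenylmethylene ketal frees the catechol as diphenylmethane is lost; aryl sulfate salts and the flavone C2–C3 bond are expected to survive neutral hydrogenation at 1 atm, and one equivalent of cold acid then converts sodium salt 16 into the hydrogen sulfate as drawn.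

## Compound list

1 | 3,4-dihydroxybenzaldehyde | O=Cc1ccc(O)c(O)c1 | starting material
2 | dichlorodiphenylmethane | ClC(Cl)(c1ccccc1)c1ccccc1 | starting material
3 | 2,2-diphenyl-1,3-benzodioxole-5-carbaldehyde | O=Cc1ccc2OC(c3ccccc3)(c3ccccc3)Oc2c1 | intermediate
4 | 5-ethynyl-2,2-diphenyl-1,3-benzodioxole | C#Cc1ccc2OC(c3ccccc3)(c3ccccc3)Oc2c1 | intermediate
5 | lithium (2,2-diphenyl-1,3-benzodioxol-5-yl)acetylide | [Li]C#Cc1ccc2OC(c3ccccc3)(c3ccccc3)Oc2c1 | intermediate
6 | lithium 1-(dimethylamino)-3-(2,2-diphenyl-1,3-benzodioxol-5-yl)prop-2-yn-1-olate (racemic) | CN(C)C(O[Li])C#Cc1ccc2OC(c3ccccc3)(c3ccccc3)Oc2c1 | intermediate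
7 | 3-(2,2-diphenyl-1,3-benzodioxol-5-yl)prop-2-ynal | O=CC#Cc1ccc2OC(c3ccccc3)(c3ccccc3)Oc2c1 | intermediate
8 | 2,6-dimethoxy-1,4-benzoquinone | COC1=CC(=O)C=C(OC)C1=O | starting material
9 | 1-(3,6-dihydroxy-2,4-dimethoxyphenyl)-3-(2,2-diphenyl-1,3-benzodioxol-5-yl)prop-2-yn-1-one | COc1cc(O)c(C(=O)C#Cc2ccc3OC(c4ccccc4)(c4ccccc4)Oc3c2)c(OC)c1O | intermediate
10 | (E)-3-(diethylamino)-1-(3,6-dihydroxy-2,4-dimethoxyphenyl)-3-(2,2-diphenyl-1,3-benzodioxol-5-yl)prop-2-en-1-one (the push–pull double bond isomerises easily; geometry is immaterial for closure) | CCN(CC)/C(c1ccc2OC(c3ccccc3)(c3ccccc3)Oc2c1)=C/C(=O)c1c(O)cc(OC)c(O)c1OC | intermediate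
11 | 2-(2,2-diphenyl-1,3-benzodioxol-5-yl)-6-hydroxy-5,7-dimethoxy-4H-chromen-4-one | COc1cc2oc(-c3ccc4OC(c5ccccc5)(c5ccccc5)Oc4c3)cc(=O)c2c(OC)c1O | intermediate
12 | pyridinium 2-(2,2-diphenyl-1,3-benzodioxol-5-yl)-5,7-dimethoxy-4-oxo-4H-chromen-6-yl sulfate | COc1cc2oc(-c3ccc4OC(c5ccccc5)(c5ccccc5)Oc4c3)cc(=O)c2c(OC)c1OS(=O)(=O)[O-].c1cc[nH+]cc1 | intermediate
13 | sodium 2-(2,2-diphenyl-1,3-benzodioxol-5-yl)-5,7-dimethoxy-4-oxo-4H-chromen-6-yl sulfate | COc1cc2oc(-c3ccc4OC(c5ccccc5)(c5ccccc5)Oc4c3)cc(=O)c2c(OC)c1OS(=O)(=O)[O-].[Na+] | intermediate
14 | trisodium 2-(2,2-diphenyl-1,3-benzodioxol-5-yl)-4-oxo-6-(sulfonatooxy)-4H-chromene-5,7-diolate | [O-]c1cc2oc(-c3ccc4OC(c5ccccc5)(c5ccccc5)Oc4c3)cc(=O)c2c([O-])c1OS(=O)(=O)[O-].[Na+].[Na+].[Na+] | intermediate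
15 | sodium 2-(2,2-diphenyl-1,3-benzodioxol-5-yl)-5,7-dihydroxy-4-oxo-4H-chromen-6-yl sulfate | Oc1cc2oc(-c3ccc4OC(c5ccccc5)(c5ccccc5)Oc4c3)cc(=O)c2c(O)c1OS(=O)(=O)[O-].[Na+] | intermediate
16 | sodium 2-(3,4-dihydroxyphenyl)-5,7-dihydroxy-4-oxo-4H-chromen-6-yl sulfate | O=c1cc(-c2ccc(O)c(O)c2)oc2cc(O)c(OS(=O)(=O)[O-])c(O)c12.[Na+] | intermediate
17 | 2-(3,4-dihydroxyphenyl)-5,7-dihydroxy-4-oxo-4H-chromen-6-yl hydrogen sulfate | O=c1cc(-c2ccc(O)c(O)c2)oc2cc(O)c(OS(=O)(=O)O)c(O)c12 | target

## Step count and least certain steps

Total: 8 steps. Longest linear sequence: 8 steps (1 to 17); quinone 8 is bought and enters at step 4.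

**Step 4 (key step).** The excited quinone may be consumed by cycloaddition to the alkyne or quenched by electron transfer from the electron-rich ring B before it abstracts the formyl hydrogen. The two methoxy groups may also lower the hydrogen-abstracting power of the quinone triplet. The alkynoyl radical may add to a second ynal and start oligomerisation, and conversion may stall as the coloured product competes for light.

Fallback: the same C4–C4a bond would be made by polar chemistry, setting out from 8 (with 7 as the electrophile) and coming back to the route at 9. Quinone 8 would be reduced with Na2S2O4 to 2,6-dimethoxybenzene-1,4-diol F1. Protection with chloromethyl methyl ether and i-Pr2NEt would give 1,3-dimethoxy-2,5-bis(methoxymethoxy)benzene F2. Directed ortho-lithiation of F2 (n-BuLi, TMEDA, THF, 0 °C) at the carbon between a methoxy and a methoxymethoxy group, then addition to ynal 7, would give racemic 1-[2,4-dimethoxy-3,6-bis(methoxymethoxy)phenyl]-3-(2,2-diphenyl-1,3-benzodioxol-5-yl)prop-2-yn-1-ol F3. MnO2 would oxidise this alcohol to 1-[2,4-dimethoxy-3,6-bis(methoxymethoxy)phenyl]-3-(2,2-diphenyl-1,3-benzodioxol-5-yl)prop-2-yn-1-one F4. Dilute HCl in MeOH/THF at room temperature, where phenolic methoxymethyl ethers should cleave faster than the diaryl ketal, would then return the route to 9.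

**Step 7.** Each demethylation adds a negative charge next to the sulfate, so cleavage may stop after the first methyl group. The sulfuryl group may also be lost or may migrate to a neighbouring phenoxide in the hot nucleophilic medium, and reversible thiolate addition at C2 may open ring C.

Fallback: the demethylation would be moved ahead of the sulfation, setting out from 11 and coming back to the route at 16. NaSEt in DMF under more forcing conditions (no sulfate is at risk) would give 2-(2,2-diphenyl-1,3-benzodioxol-5-yl)-5,6,7-trihydroxy-4H-chromen-4-one F5. One equivalent of benzyl bromide with KHCO3 in DMF would alkylate the most acidic 7-hydroxyl to give 7-(benzyloxy)-2-(2,2-diphenyl-1,3-benzodioxol-5-yl)-5,6-dihydroxy-4H-chromen-4-one F6. SO3·pyridine, then NaHCO3, would sulfate the 6-hydroxyl, since the 5-hydroxyl is held in a hydrogen bond to the C4 carbonyl; the product would be sodium 7-(benzyloxy)-2-(2,2-diphenyl-1,3-benzodioxol-5-yl)-5-hydroxy-4-oxo-4H-chromen-6-yl sulfate F7. Hydrogenolysis over Pd/C would remove the benzyl ether and the ketal together and rejoin the route at 16. This costs one step and depends on the 7- over 6-selectivity of the benzylation.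

**Step 5.** The electron-rich acylhydroquinone may be oxidised to the acylquinone by traces of air under basic conditions, or the sequence may stop at the enaminone without ring closure.

Fallback: the closure would be changed to the classical diketone route, setting out from 10 and coming back at 11. Hydrolysis of 10 with aqueous oxalic acid in THF would give 1-(3,6-dihydroxy-2,4-dimethoxyphenyl)-3-(2,2-diphenyl-1,3-benzodioxol-5-yl)propane-1,3-dione F8. Cyclodehydration with catalytic TsOH in toluene with azeotropic removal of water, anhydrous conditions under which the ketal should hold, would then return to 11.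

**Step 3.** Dimethylamine released on collapse of the adduct may add to the ynal, and the ynal may polymerise on concentration.

Fallback: the formyl carbon would be brought in at the alcohol oxidation level, setting out from 4 and coming back at 7. Acetylide 5, made from 4 as before, would be trapped with paraformaldehyde to give 3-(2,2-diphenyl-1,3-benzodioxol-5-yl)prop-2-yn-1-ol F9. Oxidation with MnO2 in CH2Cl2 would return to 7 without any amine present.

## Further compounds

F1 | step 4 | 2,6-dimethoxybenzene-1,4-diol | COc1cc(O)cc(OC)c1O
F2 | step 4 | 1,3-dimethoxy-2,5-bis(methoxymethoxy)benzene | COCOc1cc(OC)c(OCOC)c(OC)c1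
F3 | step 4 | 1-[2,4-dimethoxy-3,6-bis(methoxymethoxy)phenyl]-3-(2,2-diphenyl-1,3-benzodioxol-5-yl)prop-2-yn-1-ol (racemic) | COCOc1cc(OC)c(OCOC)c(OC)c1C(O)C#Cc1ccc2OC(c3ccccc3)(c3ccccc3)Oc2c1
F4 | step 4 | 1-[2,4-dimethoxy-3,6-bis(methoxymethoxy)phenyl]-3-(2,2-diphenyl-1,3-benzodioxol-5-yl)prop-2-yn-1-one | COCOc1cc(OC)c(OCOC)c(OC)c1C(=O)C#Cc1ccc2OC(c3ccccc3)(c3ccccc3)Oc2c1
F5 | step 7 | 2-(2,2-diphenyl-1,3-benzodioxol-5-yl)-5,6,7-trihydroxy-4H-chromen-4-one | O=c1cc(-c2ccc3OC(c4ccccc4)(c4ccccc4)Oc3c2)oc2cc(O)c(O)c(O)c12
F6 | step 7 | 7-(benzyloxy)-2-(2,2-diphenyl-1,3-benzodioxol-5-yl)-5,6-dihydroxy-4H-chromen-4-one | O=c1cc(-c2ccc3OC(c4ccccc4)(c4ccccc4)Oc3c2)oc2cc(OCc3ccccc3)c(O)c(O)c12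
F7 | step 7 | sodium 7-(benzyloxy)-2-(2,2-diphenyl-1,3-benzodioxol-5-yl)-5-hydroxy-4-oxo-4H-chromen-6-yl sulfate | O=c1cc(-c2ccc3OC(c4ccccc4)(c4ccccc4)Oc3c2)oc2cc(OCc3ccccc3)c(OS(=O)(=O)[O-])c(O)c12.[Na+]
F8 | step 5 | 1-(3,6-dihydroxy-2,4-dimethoxyphenyl)-3-(2,2-diphenyl-1,3-benzodioxol-5-yl)propane-1,3-dione | COc1cc(O)c(C(=O)CC(=O)c2ccc3OC(c4ccccc4)(c4ccccc4)Oc3c2)c(OC)c1O
F9 | step 3 | 3-(2,2-diphenyl-1,3-benzodioxol-5-yl)prop-2-yn-1-ol | OCC#Cc1ccc2OC(c3ccccc3)(c3ccccc3)Oc2c1
A1 | alternative 1 | 1-[2,4-bis(benzyloxy)-3-hydroxyphenyl]-3-[3,4-bis(benzyloxy)phenyl]propane-1,3-dione | O=C(CC(=O)c1ccc(OCc2ccccc2)c(OCc2ccccc2)c1)c1ccc(OCc2ccccc2)c(O)c1OCc1ccccc1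
A2 | alternative 1 | 5,7-bis(benzyloxy)-2-[3,4-bis(benzyloxy)phenyl]-6-hydroxychromen-4-one | O=c1cc(-c2ccc(OCc3ccccc3)c(OCc3ccccc3)c2)oc2cc(OCc3ccccc3)c(O)c(OCc3ccccc3)c12
A3 | alternative 2 | 5,8-dihydroxy-7,3',4'-trimethoxyflavone | COc1ccc(-c2cc(=O)c3c(O)cc(OC)c(O)c3o2)cc1OC
A4 | alternative 2 | 6-hydroxyluteolin | O=c1cc(-c2ccc(O)c(O)c2)oc2cc(O)c(O)c(O)c12
A5 | alternative 3 | 4,6-bis(benzyloxy)-2-hydroxyacetophenone | CC(=O)c1c(O)cc(OCc2ccccc2)cc1OCc1ccccc1
A6 | alternative 3 | potassium 3-acetyl-2,6-bis(benzyloxy)-4-hydroxyphenyl sulfate | CC(=O)c1c(O)cc(OCc2ccccc2)c(OS(=O)(=O)[O-])c1OCc1ccccc1.[K+]
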